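**Strategy**

The last ring to close is the cyclobutane: the bond between C5 (quaternary, CH3) and C6 (cyclobutane CH next to C11) is made by a 4-exo-tet enolate alkylation inside a cis-fused bicyclo[5.4.0]undecane. The step exploits the C4 oxygen and the C7–C8 fusion of the six- and seven-membered rings: C4 as an enone carbonyl makes C5 the only enolisable carbon, and the ring keeps the enolate oxygen away from C6, so the quaternary centre, the cyclobutane and both bridged rings form in one operation. The precursor, a cycloheptenone bearing an allylic bromide in ring A, comes from an enantioselective quinone-monoketal Diels–Alder adduct by one-carbon ring expansion; all other stereocentres are relayed from the adduct.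

Key step: step 12

Atom labels used for the target and all intermediates: C1 = quaternary carbon carrying CH3 and C12H2–O; C2, C3 = the two ring CH2; C4 = CH–O; C5 = quaternary cyclobutane carbon carrying CH3; C6 = cyclobutane CH bonded to C11; C7 = cyclobutane CH bonded to C1; C8 = cyclobutane CH bonded to C9; C9 = C=O; C10 = CH2; C11 = CH(CH3). Ring A = C6–C7–C8–C9–C10–C11. The second ring is C7–C1–C2–(C3)–C4–C5–C8; C3 is absent until step 8.

Remark on the chemistry: the configurations at C1 and C5 formed in step 2 are transient (C1 becomes sp2 in step 5, C5 is enolised in step 12), so only the cis C7/C8 pair has to be controlled there.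

**Route**

Step 1
Reactants: 1 (E)-hex-4-en-3-one
Product: 2 (2Z,4E)-3-(triethylsilyloxy)hexa-2,4-diene
Conditions: Et3SiOSO2CF3, Et3N, Et2O, 0 °C
Reagents that add atoms: triethylsilyl trifluoromethanesulfonate CC[Si](CC)(CC)OS(=O)(=O)C(F)(F)F
Why: Soft enolisation of the ethyl ketone with silyl triflate and amine deprotonates the alpha-prime CH2 and should give the cross-conjugated 2-silyloxy diene with the Z enol ether geometry (methyl outside) that a Diels–Alder reaction needs.

Step 2
Reactants: 2 (2Z,4E)-3-(triethylsilyloxy)hexa-2,4-diene; 3 1,4-dioxaspiro[4.5]deca-6,9-dien-8-one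
Product: 4 cis-fused adduct, 5',8'-dimethyl-7'-(triethylsilyloxy)-4a',5',8',8a'-tetrahydro-4'H-spiro[1,3-dioxolane-2,1'-naphthalen]-4'-one (H-4a', H-5', H-8', H-8a' all cis; C7 and C8 as in the target)
Conditions: (R)-1-(2-methylphenyl)-3,3-diphenyltetrahydro-1H,3H-pyrrolo[1,2-c][1,3,2]oxazaborole protonated with HN(SO2CF3)2 (20 mol %), CH2Cl2, −78 to −20 °C; Et3N quench
Reagents that add atoms: none
Why: Normal-demand Diels–Alder reaction in which the enol ether terminus of 2 bonds to the beta-carbon (C8) of one of the two homotopic enone units of 3, the chiral cationic oxazaborolidine screening one face so that the cis C7/C8 pair should form in the sense shown (the antipodal catalyst is taken if the facial sense proves opposite).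

Step 3
Reactants: 4 cis-fused adduct
Product: 5 allylic alcohol (C6–OH cis to the C7–C1 bond, trans to H7)
Conditions: (i-Bu)2AlH, CH2Cl2, −78 °C; Rochelle salt work-up
Reagents that add atoms: none
Why: 1,2-Reduction of the ring A enone by hydride delivered to the convex face of the cis-fused bicycle (the face of H7 and H8) should place the new hydroxyl on the concave face, while silyl enol ether and ketal are inert.

Step 4
Reactants: 5 allylic alcohol
Product: 6 triisopropylsilyl ether of 5
Conditions: i-Pr3SiOSO2CF3, 2,6-lutidine, CH2Cl2, −78 to 0 °C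
Reagents that add atoms: triisopropylsilyl trifluoromethanesulfonate CC(C)[Si](C(C)C)(C(C)C)OS(=O)(=O)C(F)(F)F
Why: Silylation with the reactive triflate protects the hindered allylic alcohol as an ether that tolerates the organocopper, zinc carbenoid and ferric chloride steps and, unlike an ester, cannot enter allylic substitution.

Step 5
Reactants: 6 triisopropylsilyl ether
Product: 7 enone, 5',8'-dimethyl-4'-(triisopropylsilyloxy)-4',4a',8',8a'-tetrahydro-7'H-spiro[1,3-dioxolane-2,1'-naphthalen]-7'-one (C1=C2 double bond)
Conditions: Pd(OAc)2 (1.1 equiv), MeCN, rt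
Reagents that add atoms: none
Why: Saegusa–Ito oxidation, in which palladium diacetate converts the silyl enol ether into the C2-bound palladium enolate and syn beta-hydride elimination of H1 gives the C1=C2 enone regiospecifically, making C1 the beta-carbon for step 7.

Step 6
Reactants: 8 (tributylstannyl)methanol; 9 benzyl bromide
Product: 10 tributyl[(benzyloxy)methyl]stannane
Conditions: NaH, THF/DMF, 0 °C to rt
Reagents that add atoms: none
Why: Williamson etherification of the primary stannyl carbinol gives the tin precursor of benzyloxymethyllithium.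

Step 7
Reactants: 7 enone; 10 tributyl[(benzyloxy)methyl]stannane
Product: 11 trimethylsilyl enol ether (C2=C4–OSiMe3) with quaternary C1 (CH3 and CH2OBn, CH2OBn cis to H7)
Conditions: 10, n-BuLi, THF, −78 °C; CuBr·SMe2 (0.5 equiv per lithium); Me3SiCl, then 7, −78 to −40 °C; Et3N, pentane work-up
Reagents that add atoms: chlorotrimethylsilane C[Si](C)(C)Cl
Why: Tin–lithium exchange gives benzyloxymethyllithium, whose cuprate should add 1,4 to the beta,beta-disubstituted enone under Me3SiCl acceleration from the convex face anti to the ring A bond at C7, which sets quaternary C1 and traps the enolate regiospecifically as the C2=C4 silyl enol ether.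

Step 8
Reactants: 11 trimethylsilyl enol ether
Product: 12 1-(trimethylsilyloxy)cyclopropane (new CH2 = C3 bridging C2 and C4)
Conditions: Et2Zn, CH2I2, CH2Cl2, 0 °C to rt
Reagents that add atoms: diiodomethane ICI
Why: Simmons–Smith cyclopropanation (Furukawa conditions) should take place only at the electron-rich silyl enol ether, and its facial course is irrelevant because both new centres are destroyed in step 9.

Step 9
Reactants: 12 siloxycyclopropane
Product: 14 cycloheptenone, 5'-[(benzyloxy)methyl]-5',9'-dimethyl-4'-(triisopropylsilyloxy)-4',4a',9',9a'-tetrahydrospiro[1,3-dioxolane-2,1'-benzo[7]annulen]-8'(5'H)-one, via beta-chloro ketone 13 (not isolated)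
Conditions: FeCl3 (2.2 equiv), DMF, 0 °C; then NaOAc, MeOH, 65 °C
Reagents that add atoms: none
Why: Ferric chloride oxidises the siloxycyclopropane to an alkoxy radical, beta-scission of the internal bond gives the ring-expanded radical that is chlorinated at C2, and acetate-induced loss of HCl gives the C2=C3 enone, a one-carbon ring expansion of the Saegusa type with C3 as the inserted carbon.

Step 10
Reactants: 14 cycloheptenone
Product: 15 allylic alcohol (C6–OH cis to the C7–C1 bond)
Conditions: Bu4NF, THF, 0 °C to rt
Reagents that add atoms: none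
Why: Fluoride cleaves the triisopropylsilyl ether and leaves enone, benzyl ether and ketal untouched.

Step 11
Reactants: 15 allylic alcohol
Product: 16 allylic bromide (Br at C6 cis to H7, trans to the C7–C1 bond)
Conditions: CBr4, PPh3, 2,6-lutidine, CH2Cl2, 0 °C; used at once
Reagents that add atoms: carbon tetrabromide BrC(Br)(Br)Br
Why: Appel bromination, in which bromide displaces the alkoxyphosphonium ion with inversion at allylic C6 to give the configuration needed for backside attack by C5, attack at C10 (SN2') being disfavoured next to the ketal carbon.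

Step 12
Reactants: 16 allylic bromide
Product: 18 tricyclic dienone ketal (C5–C6 closed; C2=C3–C4=O, C10=C11, C9 dioxolane, 12-O-benzyl), via potassium dienolate 17 (not isolated)
Conditions: KN(SiMe3)2 (1.2 equiv), THF, −78 °C to rt
Reagents that add atoms: none
Why: KN(SiMe3)2 removes the only acidic C–H (H5, alpha-prime to the enone, since C1 is quaternary and no gamma-hydrogen exists) and the cross-conjugated potassium dienolate displaces the allylic bromide at C6 by SN2 with inversion, an intramolecular ketone-enolate alkylation of the kind long used to close the cyclobutane of pinane- and copaane-type terpenes. The cyclobutane C5–C6–C7–C8 closes in the 4-exo-tet mode, and with it the bicyclo[3.1.1]heptene (ring A bridged by C5) and the bicyclo[4.1.1]octenone (seven-membered ring bridged by C6) are completed. C5 becomes quaternary with its methyl anti to the seven-membered bridge because C4 is held in that ring and only the enolate face turned toward ring A can reach C6, and C6 is fixed by inversion of the bromide that stands trans to C1. C- over O-alkylation is secured by the endocyclic enolate geometry (oxygen trans to C8, pointing away from C6), E2 is suppressed because H7 is syn to bromine and C11 is vinylic, and SN2' attack at C10 is blocked by the neighbouring ketal carbon. The cis ring fusion places C5 axial and bromine pseudo-equatorial on ring A in the reactive conformer, which provides the backside trajectory.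

Step 13
Reactants: 18 tricyclic dienone ketal
Product: 20 hydroxy enone (C4–OH cis to C12; C9=O conjugated with C10=C11; C2=C3; 12-O-benzyl), via allylic alcohol ketal 19 (not isolated)
Conditions: NaBH4, CeCl3·7H2O, MeOH, −78 to 0 °C; then 1 M HCl, THF, 0 °C to rt
Reagents that add atoms: water O
Why: Luche reduction delivers hydride 1,2 to the enone from the face syn to the C1 methyl and anti to the larger CH2OBn group across the seven-membered ring, which should give the C4 alcohol cis to C12, and dilute acid then hydrolyses the allylic ketal to the C9 enone while bridgehead C8 cannot epimerise.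

Step 14
Reactants: 20 hydroxy enone
Product: 21 11-methyl ketone (C4–OH, C2=C3, 12-O-benzyl; C11 methyl on the side of C7)
Conditions: Me2CuLi (from MeLi and CuI, 4 equiv), Et2O, −78 to −30 °C; NH4Cl work-up
Reagents that add atoms: methyllithium [Li]C
Why: Conjugate addition of the Gilman cuprate to the bicyclo[3.1.1]heptenone should occur from the enone face anti to the C5 bridge and its methyl, as in verbenone-type enones, which sets C11 with its methyl syn to the C7–H bridge.

Step 15
Reactants: 21 11-methyl ketone
Product: 22 keto diol (4-OH, 12-OH, C9 ketone; 1S,4R,5R,6S,7S,8R,11R in the labels above)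
Conditions: H2 (1 atm), Pd/C (10 wt %), EtOAc/EtOH, rt
Reagents that add atoms: none
Why: Heterogeneous hydrogenation saturates the C2=C3 double bond and removes the benzyl ether in one operation, leaving the ketone and all stereocentres unaffected.

Step 16
Reactants: 22 keto diol; 23 angelic acid ((Z)-2-methylbut-2-enoic acid)
Product: 24 target diangelate
Conditions: 23 (6 equiv), 2,4,6-trichlorobenzoyl chloride, Et3N, toluene, rt; then 22, 80 °C
Reagents that add atoms: none
Why: Yamaguchi-type acylation through the mixed anhydride of angelic and 2,4,6-trichlorobenzoic acids, run without a nucleophilic amine catalyst, should esterify both hydroxyls while keeping the Z geometry that 4-(dimethylamino)pyridine or acid chlorides would isomerise to tiglate.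

**Compound list**

1 | (E)-hex-4-en-3-one | CCC(=O)/C=C/C | starting material
2 | (2Z,4E)-3-(triethylsilyloxy)hexa-2,4-diene | C/C=C(\O[Si](CC)(CC)CC)/C=C/C | intermediate
3 | 1,4-dioxaspiro[4.5]deca-6,9-dien-8-one | O=C1C=CC2(OCCO2)C=C1 | starting material
4 | cis-fused Diels–Alder adduct (ring A enone, C9 dioxolane, C2=C4 triethylsilyl enol ether; H1, H5, H7, H8 all cis) | C[C@@H]1C=C(O[Si](CC)(CC)CC)[C@H](C)[C@H]2[C@@H]1C(=O)C=CC23OCCO3 | intermediate
5 | allylic alcohol of 4 (C6–OH cis to the C7–C1 bond) | C[C@@H]1C=C(O[Si](CC)(CC)CC)[C@H](C)[C@H]2[C@@H]1[C@@H](O)C=CC23OCCO3 | intermediate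
6 | triisopropylsilyl ether of 5 | C[C@@H]1C=C(O[Si](CC)(CC)CC)[C@H](C)[C@H]2[C@@H]1[C@@H](O[Si](C(C)C)(C(C)C)C(C)C)C=CC23OCCO3 | intermediate
7 | bicyclic enone (C4=O, C1=C2, C1 methyl) | CC1=CC(=O)[C@H](C)[C@H]2[C@@H]1[C@@H](O[Si](C(C)C)(C(C)C)C(C)C)C=CC23OCCO3 | intermediate
8 | (tributylstannyl)methanol | CCCC[Sn](CCCC)(CCCC)CO | starting material
9 | benzyl bromide | BrCc1ccccc1 | starting material
10 | tributyl[(benzyloxy)methyl]stannane | CCCC[Sn](CCCC)(CCCC)COCc1ccccc1 | intermediate
11 | trimethylsilyl enol ether with quaternary C1 (CH3, CH2OBn cis to H7) | c1ccccc1COC[C@@]1(C)C=C(O[Si](C)(C)C)[C@H](C)[C@H]2[C@@H]1[C@@H](O[Si](C(C)C)(C(C)C)C(C)C)C=CC23OCCO3 | intermediate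
12 | 1-(trimethylsilyloxy)cyclopropane (C3 bridging C2 and C4; either cyclopropane face serves) | c1ccccc1COC[C@@]1(C)[C@H]4C[C@@]4(O[Si](C)(C)C)[C@H](C)[C@H]2[C@@H]1[C@@H](O[Si](C(C)C)(C(C)C)C(C)C)C=CC23OCCO3 | intermediate
13 | beta-chloro ketone (Cl on C2, either epimer; not isolated) | c1ccccc1COC[C@@]1(C)C(Cl)CC(=O)[C@H](C)[C@H]2[C@@H]1[C@@H](O[Si](C(C)C)(C(C)C)C(C)C)C=CC23OCCO3 | intermediate
14 | cis-fused cycloheptenone (C2=C3–C4=O, C1 quaternary, C6–OSi(i-Pr)3, C9 dioxolane) | c1ccccc1COC[C@@]1(C)C=CC(=O)[C@H](C)[C@H]2[C@@H]1[C@@H](O[Si](C(C)C)(C(C)C)C(C)C)C=CC23OCCO3 | intermediate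
15 | allylic alcohol (C6–OH cis to the C7–C1 bond) | c1ccccc1COC[C@@]1(C)C=CC(=O)[C@H](C)[C@H]2[C@@H]1[C@@H](O)C=CC23OCCO3 | intermediate
16 | allylic bromide (Br at C6 cis to H7) | c1ccccc1COC[C@@]1(C)C=CC(=O)[C@H](C)[C@H]2[C@@H]1[C@H](Br)C=CC23OCCO3 | intermediate
17 | potassium dienolate of 16 (not isolated) | c1ccccc1COC[C@@]1(C)C=CC([O-])=C(C)[C@H]2[C@@H]1[C@H](Br)C=CC23OCCO3.[K+] | intermediate
18 | tricyclic dienone ketal (cyclobutane closed) | c1ccccc1COC[C@@]1(C)C=CC(=O)[C@]2(C)[C@@H]3[C@H]1[C@H]2C4(OCCO4)C=C3 | intermediate
19 | C4 allylic alcohol of 18 (not isolated) | c1ccccc1COC[C@@]1(C)C=C[C@@H](O)[C@]2(C)[C@@H]3[C@H]1[C@H]2C4(OCCO4)C=C3 | intermediate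
20 | hydroxy enone (C4–OH, C9=O, C10=C11, C2=C3) | c1ccccc1COC[C@@]1(C)C=C[C@@H](O)[C@]2(C)[C@@H]3[C@H]1[C@H]2C(=O)C=C3 | intermediate
21 | 11-methyl ketone (C4–OH, C2=C3, 12-O-benzyl) | c1ccccc1COC[C@@]1(C)C=C[C@@H](O)[C@]2(C)[C@@H]3[C@H]1[C@H]2C(=O)C[C@H]3C | intermediate
22 | keto diol | OC[C@@]1(C)CC[C@@H](O)[C@]2(C)[C@@H]3[C@H]1[C@H]2C(=O)C[C@H]3C | intermediate
23 | angelic acid | C/C=C(/C)C(=O)O | starting material
24 | target, 4,12-bis[(Z)-2-methylbut-2-enoyloxy] C9 ketone (1S,4R,5R,6S,7S,8R,11R in the labels above) | C/C=C(/C)C(=O)OC[C@@]1(C)CC[C@@H](OC(=O)/C(C)=C\C)[C@]2(C)[C@@H]3[C@H]1[C@H]2C(=O)C[C@H]3C | target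

**Count and risks**

Total steps: 16. Longest linear sequence: 15 (steps 1–5 and 7–16; step 6 is a one-step side branch).

Steps most likely to fail:

Step 12 (key step). Ionisation or loss of HBr from the secondary allylic bromide, or participation of the benzyl ether oxygen at C6, may outrun the strained 4-exo closure. The fallback sets out from alcohol 15 and comes back at 18. Alcohol 15, whose C6 oxygen stands cis to C1, is converted with methyl chloroformate and pyridine into the allylic methyl carbonate F1. Treatment with Pd2(dba)3 and 1,2-bis(diphenylphosphino)ethane in THF at 60 °C lets zerovalent palladium ionise the carbonate anti to oxygen. The methoxide released on loss of CO2 deprotonates C5, and the enolate attacks the allyl terminus C6 anti to palladium (Tsuji–Trost alkylation, net retention). This gives 18 without the bromide and without an inversion step.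

Step 7. Conjugate addition to the hindered beta,beta-disubstituted enone may be too slow, so that benzyloxymethyllithium or its cuprate decomposes (Wittig rearrangement) or adds 1,2. The fallback sets out from 6 and comes back at 14, placing C12 after the ring expansion. Silyl enol ether 6 is cyclopropanated (Et2Zn, CH2I2) to the siloxycyclopropane F2. FeCl3 in DMF then NaOAc in MeOH opens it through the beta-chloro ketone F3 to the cycloheptenone F4, which still carries H1. Equilibrating silylation (t-BuMe2SiOSO2CF3, Et3N, CH2Cl2, rt) gives the linearly conjugated silyl dienol ether F5. Vinylogous Mukaiyama alkylation with benzyl chloromethyl ether and ZnBr2 attacks the gamma-carbon C1 from the convex face and returns 14.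

Step 2. Facial or regiochemical control may be poor with this 1,4-disubstituted diene, or the acidic catalyst may protodesilylate it. The fallback sets out from 2 and 3 and comes back at 5. The uncatalysed Diels–Alder reaction (toluene, 110 °C, sealed tube) gives 4 together with the enantiomer of 4 F6. Reduction as in step 3 gives 5 together with the enantiomer of 5 F7. Alcohol 5 is then separated by preparative chromatography on a chiral stationary phase and enters step 4.

Further compounds
F1 | step 12 | allylic methyl carbonate of 15 | c1ccccc1COC[C@@]1(C)C=CC(=O)[C@H](C)[C@H]2[C@@H]1[C@@H](OC(=O)OC)C=CC23OCCO3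
F2 | step 7 | 1-(triethylsilyloxy)cyclopropane from 6 | C[C@@H]1[C@H]4C[C@@]4(O[Si](CC)(CC)CC)[C@H](C)[C@H]2[C@@H]1[C@@H](O[Si](C(C)C)(C(C)C)C(C)C)C=CC23OCCO3
F3 | step 7 | beta-chloro ketone lacking C12 (Cl on C2, either epimer) | C[C@@H]1C(Cl)CC(=O)[C@H](C)[C@H]2[C@@H]1[C@@H](O[Si](C(C)C)(C(C)C)C(C)C)C=CC23OCCO3
F4 | step 7 | cycloheptenone lacking C12 | C[C@@H]1C=CC(=O)[C@H](C)[C@H]2[C@@H]1[C@@H](O[Si](C(C)C)(C(C)C)C(C)C)C=CC23OCCO3
F5 | step 7 | tert-butyldimethylsilyl dienol ether (C1=C2, C3=C4) | CC1=CC=C(O[Si](C)(C)C(C)(C)C)[C@H](C)[C@H]2[C@@H]1[C@@H](O[Si](C(C)C)(C(C)C)C(C)C)C=CC23OCCO3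
F6 | step 2 | enantiomer of 4 | C[C@H]1C=C(O[Si](CC)(CC)CC)[C@@H](C)[C@@H]2[C@H]1C(=O)C=CC23OCCO3
F7 | step 2 | enantiomer of 5 | C[C@H]1C=C(O[Si](CC)(CC)CC)[C@@H](C)[C@@H]2[C@H]1[C@H](O)C=CC23OCCO3
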